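**Strategy.** The route rests on cutting the C10–C11 bond of the oxepane after raising C12 to a lactone carbonyl. C10–C11–C12 is then an acetate aldol unit hung between the C7 oxygen and C9, which are cis-1,3 on the all-cis oxolane. A SmI2 Reformatsky closure of a C7 bromoacetate onto a C9 formyl group forms that bond, the seven-membered ring of the 2,7-dioxabicyclo[4.2.1]nonane and the C10 carbinol in one operation. The precursor is the all-cis 2-(2-silyloxyethyl)-5-formyloxolan-3-yl bromoacetate, made from dimethyl L-malate by carbenoid C–H insertion. The lactone carbonyl later carries C13–C15, and both bromides come from alcohols by inversion.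

Key step: step 10

Remark: the chain is numbered C1 (alkyne CH) to C15 (CH3); the oxolane oxygen joins C6 and C9, the oxepane oxygen joins C7 and C12. TBS = tert-butyldimethylsilyl, TBDPS = tert-butyldiphenylsilyl, TIPS = triisopropylsilyl. Compounds 1, 2, 12, 18 and 28 are taken as purchasable.

**Step 1**
Reactants: 1 dimethyl (S)-malate; 2 2-(TBS-oxy)ethanol
Product: 4 dimethyl (2S)-2-[2-(TBS-oxy)ethoxy]butanedioate, via 2-(TBS-oxy)ethyl triflate 3 (not isolated)
Conditions: 2, Tf2O, 2,6-di-tert-butyl-4-methylpyridine, CH2Cl2, −78 °C; then 1, −78 °C → rt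
Reagents that add atoms: none
Why: Williamson-type O-alkylation of the α-hydroxy ester by a primary alkyl triflate with a hindered pyridine as acid scavenger needs no strong base, so β-elimination to the fumarate and racemisation at C6 should not occur; the stereocentre is not touched.

**Step 2**
Reactants: 4 dimethyl (2S)-2-[2-(TBS-oxy)ethoxy]butanedioate
Product: 5 (2S)-2-[2-(TBS-oxy)ethoxy]-4-methoxy-4-oxobutanoic acid
Conditions: LiOH·H2O (1.0 equiv), THF/H2O 3:1, 0 °C; then 1 M HCl to pH 3 at 0 °C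
Reagents that add atoms: lithium hydroxide, [Li+].[OH-]
Why: Regioselective ester saponification, in which the ester on the alkoxy-bearing carbon is the more electrophilic one (inductive activation, lithium chelation by the ether oxygen) and should be hydrolysed first by one equivalent of hydroxide.

**Step 3**
Reactants: 5 (2S)-2-[2-(TBS-oxy)ethoxy]-4-methoxy-4-oxobutanoic acid
Product: 7 methyl (3S)-3-[2-(TBS-oxy)ethoxy]-5-diazo-4-oxopentanoate, via ethyl carbonic mixed anhydride 6 (not isolated)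
Conditions: ClCO2Et, Et3N, THF, −15 °C; then TMSCHN2 (2 M in hexanes), MeCN, 0 °C → rt
Reagents that add atoms: (trimethylsilyl)diazomethane, C[Si](C)(C)C=[N+]=[N-]
Why: Acylation of a diazoalkane by a mixed carbonic anhydride (Arndt–Eistert-type diazoketone synthesis) should give the α-alkoxy diazoketone; the carbon brought in becomes C8 and the mild activation leaves C6 untouched.

**Step 4**
Reactants: 7 methyl (3S)-3-[2-(TBS-oxy)ethoxy]-5-diazo-4-oxopentanoate
Product: 8 methyl 2-[(2S,5S)-5-(TBS-oxymethyl)-3-oxooxolan-2-yl]acetate (2,5-cis)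
Conditions: Rh2(OAc)4 (2 mol %), CH2Cl2, rt, slow addition of 7
Reagents that add atoms: none
Why: Rhodium-carbenoid 1,5 C–H insertion into the ether-activated O–CH2 bond closes the oxolan-3-one and sets C9, the CH2OTBS group lying pseudo-equatorial in the insertion transition state so that it ends cis to the C6 side chain; the C4 ester offers no competing 1,5 C–H bond.

**Step 5**
Reactants: 8 methyl 2-[(2S,5S)-5-(TBS-oxymethyl)-3-oxooxolan-2-yl]acetate
Product: 10 2-[(2S,3S,5S)-5-(TBS-oxymethyl)-3-hydroxyoxolan-2-yl]ethanol (all-cis), via cis-fused bicyclic γ-lactone 9 (not isolated)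
Conditions: LiBH(s-Bu)3, THF, −78 °C; then LiAlH4, −78 → 0 °C; aq. NaOH work-up
Reagents that add atoms: none
Why: Ketone reduction by a bulky trialkylborohydride from the ring face opposite the two cis substituents sets C7 with its oxygen cis to both (the alkoxide closes onto the neighbouring ester), and LiAlH4 then reduces the lactone to the primary alcohol.

**Step 6**
Reactants: 10 2-[(2S,3S,5S)-5-(TBS-oxymethyl)-3-hydroxyoxolan-2-yl]ethanol
Product: 11 (2S,3S,5S)-5-(TBS-oxymethyl)-2-[2-(TBDPS-oxy)ethyl]oxolan-3-ol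
Conditions: TBDPSCl, imidazole, CH2Cl2, 0 °C
Reagents that add atoms: tert-butyl(chloro)diphenylsilane, CC(C)(C)[Si](Cl)(c1ccccc1)c1ccccc1
Why: Selective silylation of the primary hydroxyl over the secondary ring hydroxyl with a bulky silyl chloride.

**Step 7**
Reactants: 11 (2S,3S,5S)-5-(TBS-oxymethyl)-2-[2-(TBDPS-oxy)ethyl]oxolan-3-ol; 12 bromoacetyl bromide
Product: 13 (2S,3S,5S)-5-(TBS-oxymethyl)-2-[2-(TBDPS-oxy)ethyl]oxolan-3-yl bromoacetate
Conditions: pyridine, CH2Cl2, −20 → 0 °C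
Reagents that add atoms: none
Why: O-Acylation of the secondary alcohol by an acid bromide with pyridine at low temperature installs the bromoacetate with retention at C7.

**Step 8**
Reactants: 13 (2S,3S,5S)-5-(TBS-oxymethyl)-2-[2-(TBDPS-oxy)ethyl]oxolan-3-yl bromoacetate
Product: 14 (2S,3S,5S)-2-[2-(TBDPS-oxy)ethyl]-5-(hydroxymethyl)oxolan-3-yl bromoacetate
Conditions: CSA (10 mol %), MeOH/CH2Cl2 1:1, 0 °C
Reagents that add atoms: none
Why: Acid-catalysed methanolysis removes the primary TBS ether far faster than the primary TBDPS ether and leaves the bromoacetate intact.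

**Step 9**
Reactants: 14 (2S,3S,5S)-2-[2-(TBDPS-oxy)ethyl]-5-(hydroxymethyl)oxolan-3-yl bromoacetate
Product: 15 (2S,3S,5S)-2-[2-(TBDPS-oxy)ethyl]-5-formyloxolan-3-yl bromoacetate (all-cis)
Conditions: Dess–Martin periodinane, CH2Cl2, 0 °C → rt; used at once
Reagents that add atoms: none
Why: Dess–Martin oxidation gives the α-alkoxy aldehyde under near-neutral conditions that should neither epimerise C9 nor disturb the bromoacetate.

**Step 10**
Reactants: 15 (2S,3S,5S)-2-[2-(TBDPS-oxy)ethyl]-5-formyloxolan-3-yl bromoacetate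
Product: 16 (1S,5R,6S,8S)-8-[2-(TBDPS-oxy)ethyl]-5-hydroxy-2,7-dioxabicyclo[4.2.1]nonan-3-one
Conditions: SmI2 (2.5 equiv, 0.1 M in THF), THF, −78 °C, slow addition of 15 (final 0.005 M); aq. work-up
Reagents that add atoms: none
Why: SmI2 (two equivalents of divalent samarium) reduces the C–Br bond to a trivalent samarium ester enolate, which adds to the C10 aldehyde through a samarium-bridged cyclic aldol transition state and gives the β-hydroxy lactone on work-up. The closest known reaction type is the SmI2-mediated intramolecular Reformatsky reaction of ω-(bromoacetoxy) aldehydes, which is established for medium-ring β-hydroxy lactones. The oxepanone ring closes in the 7-exo-trig mode, which is feasible here because the C7 ester oxygen and the C9 formyl group are cis on the oxolane and so lie within bonding distance. The new C10 stereocentre is controlled by chelation of samarium between the aldehyde oxygen and the oxolane oxygen: with the carbonyl held syn to that oxygen, the enolate, which can only arrive from the C7 side, adds to the face that leaves the hydroxyl syn to the oxolane oxygen (10R). The step needs C–Br reduction to outrun ketyl formation and ring closure to outrun intermolecular addition; the first is secured by the much easier reduction of an α-bromo ester at −78 °C, the second by the cis-1,3 tether together with slow addition to excess SmI2 at high dilution.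

**Step 11**
Reactants: 16 (1S,5R,6S,8S)-8-[2-(TBDPS-oxy)ethyl]-5-hydroxy-2,7-dioxabicyclo[4.2.1]nonan-3-one
Product: 17 (1S,5R,6S,8S)-5-(TBS-oxy)-8-[2-(TBDPS-oxy)ethyl]-2,7-dioxabicyclo[4.2.1]nonan-3-one
Conditions: TBSOTf, 2,6-lutidine, CH2Cl2, −78 °C
Reagents that add atoms: tert-butyldimethylsilyl triflate, CC(C)(C)[Si](C)(C)OS(=O)(=O)C(F)(F)F
Why: Silylation with a silyl triflate and a hindered base at −78 °C protects the β-hydroxyl without retro-aldol cleavage or β-elimination, so that the lactone can then meet a basic nucleophile.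

**Step 12**
Reactants: 17 (1S,5R,6S,8S)-5-(TBS-oxy)-8-[2-(TBDPS-oxy)ethyl]-2,7-dioxabicyclo[4.2.1]nonan-3-one; 18 2-ethyl-1,3-dithiane
Product: 20 (1S,5R,6S,8S)-5-(TBS-oxy)-8-[2-(TBDPS-oxy)ethyl]-3-(2-ethyl-1,3-dithian-2-yl)-2,7-dioxabicyclo[4.2.1]nonan-3-ol (hemiketal, in equilibrium with the open C7-hydroxy C12-ketone), via 2-ethyl-2-lithio-1,3-dithiane 19 (not isolated)
Conditions: 18, n-BuLi, THF, −30 °C; then 17, −78 °C; aq. work-up
Reagents that add atoms: none
Why: Corey–Seebach acyl-anion addition, in which the lithiated dithiane adds once to the lactone carbonyl and the congested adduct resists a second addition.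

**Step 13**
Reactants: 20 hemiketal of step 12
Product: 21 (1S,3R,5R,6S,8S)-5-(TBS-oxy)-8-[2-(TBDPS-oxy)ethyl]-3-(2-ethyl-1,3-dithian-2-yl)-2,7-dioxabicyclo[4.2.1]nonane
Conditions: Et3SiH, BF3·OEt2, CH2Cl2, −78 → −20 °C
Reagents that add atoms: none
Why: Lewis-acid-mediated reductive etherification (hemiketal to oxocarbenium ion to ether) sets C12, hydride adding from the face turned to the one-carbon C8 bridge, away from the O–C6 bridge with its side chain and from the C10 silyloxy group, which leaves the C13 carbon on the face it has in the target.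

**Step 14**
Reactants: 21 dithiane ether of step 13
Product: 22 1-[(1S,3R,5R,6S,8S)-5-(TBS-oxy)-8-[2-(TBDPS-oxy)ethyl]-2,7-dioxabicyclo[4.2.1]nonan-3-yl]propan-1-one
Conditions: MeI, CaCO3, MeCN/H2O 9:1, 45 °C
Reagents that add atoms: water, O
Why: Alkylative dithiane hydrolysis unmasks the C13 ketone under buffered conditions that spare both silyl ethers and the epimerisable C12.

**Step 15**
Reactants: 22 ethyl ketone of step 14
Product: 23 (1R)-1-[(1S,3R,5R,6S,8S)-5-(TBS-oxy)-8-[2-(TBDPS-oxy)ethyl]-2,7-dioxabicyclo[4.2.1]nonan-3-yl]propan-1-ol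
Conditions: LiBH(s-Bu)3, THF, −78 °C
Reagents that add atoms: none
Why: Felkin–Anh-controlled reduction of the α-alkoxy ketone by a bulky, non-chelating hydride, which arrives anti to the C12–O bond past the C12 hydrogen, should give the 12,13-syn (13R) alcohol.

**Step 16**
Reactants: 23 C13 alcohol of step 15
Product: 24 (1S,3R,5R,6S,8S)-8-[2-(TBDPS-oxy)ethyl]-3-[(1R)-1-hydroxypropyl]-2,7-dioxabicyclo[4.2.1]nonan-5-ol
Conditions: CSA (20 mol %), MeOH/CH2Cl2 1:1, rt
Reagents that add atoms: none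
Why: Acid-catalysed methanolysis cleaves the secondary TBS ether while the far more acid-stable primary TBDPS ether survives.

**Step 17**
Reactants: 24 C10,C13-diol of step 16
Product: 25 (1S,3R,5S,6S,8S)-5-bromo-3-[(1S)-1-bromopropyl]-8-[2-(TBDPS-oxy)ethyl]-2,7-dioxabicyclo[4.2.1]nonane
Conditions: CBr4, P(n-Oct)3, toluene, 70 °C
Reagents that add atoms: carbon tetrabromide, BrC(Br)(Br)Br
Why: Appel-type bromination through alkoxyphosphonium ions, each displaced by bromide with SN2 inversion (10R to 10S, 13R to 13S), the nucleophile entering C10 from the open face turned to the C8 bridge.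

**Step 18**
Reactants: 25 dibromide of step 17
Product: 26 2-[(1S,3R,5S,6S,8S)-5-bromo-3-[(1S)-1-bromopropyl]-2,7-dioxabicyclo[4.2.1]nonan-8-yl]ethanol
Conditions: HF·pyridine, pyridine, THF, 0 °C → rt
Reagents that add atoms: none
Why: Fluoride-mediated desilylation under mildly acidic conditions frees the primary alcohol without base-induced loss of HBr.

**Step 19**
Reactants: 26 bromo alcohol of step 18
Product: 27 2-[(1S,3R,5S,6S,8S)-5-bromo-3-[(1S)-1-bromopropyl]-2,7-dioxabicyclo[4.2.1]nonan-8-yl]acetaldehyde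
Conditions: Dess–Martin periodinane, CH2Cl2, 0 °C → rt
Reagents that add atoms: none
Why: Dess–Martin oxidation gives the β-alkoxy aldehyde under non-basic conditions, which avoids β-elimination of the ring oxygen.

**Step 20**
Reactants: 27 aldehyde of step 19; 28 1,3-bis(triisopropylsilyl)propyne
Product: 30 (1S,3R,5S,6S,8S)-5-bromo-3-[(1S)-1-bromopropyl]-8-[(2Z)-5-(triisopropylsilyl)pent-2-en-4-yn-1-yl]-2,7-dioxabicyclo[4.2.1]nonane, via 3-lithio-1,3-bis(triisopropylsilyl)propyne 29 (not isolated)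
Conditions: 28, n-BuLi, THF, −20 °C; then 27, −78 → −40 °C; aq. work-up
Reagents that add atoms: none
Why: Peterson olefination with a lithiated bis-silyl propyne, in which addition and syn loss of silanolate from the β-silyl alkoxide should give the Z-enyne preferentially at a temperature where the secondary bromides are not attacked.

**Step 21**
Reactants: 30 silyl enyne of step 20
Product: 31 (1S,3R,5S,6S,8S)-5-bromo-3-[(1S)-1-bromopropyl]-8-[(2Z)-pent-2-en-4-yn-1-yl]-2,7-dioxabicyclo[4.2.1]nonane (target)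
Conditions: Bu4NF, THF, −20 → 0 °C
Reagents that add atoms: none
Why: Fluoride-mediated protodesilylation cleaves the C(sp)–Si bond at low temperature, where the secondary bromides are stable, and gives the terminal enyne.

**Compound list**

1 | dimethyl (S)-malate | COC(=O)C[C@H](O)C(=O)OC | starting material
2 | 2-(TBS-oxy)ethanol | CC(C)(C)[Si](C)(C)OCCO | starting material
3 | 2-(TBS-oxy)ethyl triflate | CC(C)(C)[Si](C)(C)OCCOS(=O)(=O)C(F)(F)F | intermediate
4 | dimethyl (2S)-2-[2-(TBS-oxy)ethoxy]butanedioate | COC(=O)C[C@H](OCCO[Si](C)(C)C(C)(C)C)C(=O)OC | intermediate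
5 | (2S)-2-[2-(TBS-oxy)ethoxy]-4-methoxy-4-oxobutanoic acid | COC(=O)C[C@H](OCCO[Si](C)(C)C(C)(C)C)C(=O)O | intermediate
6 | ethyl carbonic mixed anhydride of 5 | COC(=O)C[C@H](OCCO[Si](C)(C)C(C)(C)C)C(=O)OC(=O)OCC | intermediate
7 | methyl (3S)-3-[2-(TBS-oxy)ethoxy]-5-diazo-4-oxopentanoate | COC(=O)C[C@H](OCCO[Si](C)(C)C(C)(C)C)C(=O)C=[N+]=[N-] | intermediate
8 | methyl 2-[(2S,5S)-5-(TBS-oxymethyl)-3-oxooxolan-2-yl]acetate | COC(=O)C[C@@H]1O[C@H](CO[Si](C)(C)C(C)(C)C)CC1=O | intermediate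
9 | (3aS,5S,6aS)-5-(TBS-oxymethyl)tetrahydrofuro[3,2-b]furan-2(3H)-one | O=C1C[C@@H]2O[C@H](CO[Si](C)(C)C(C)(C)C)C[C@@H]2O1 | intermediate
10 | 2-[(2S,3S,5S)-5-(TBS-oxymethyl)-3-hydroxyoxolan-2-yl]ethanol | OCC[C@@H]1O[C@H](CO[Si](C)(C)C(C)(C)C)C[C@@H]1O | intermediate
11 | (2S,3S,5S)-5-(TBS-oxymethyl)-2-[2-(TBDPS-oxy)ethyl]oxolan-3-ol | CC(C)(C)[Si](c1ccccc1)(c1ccccc1)OCC[C@@H]1O[C@H](CO[Si](C)(C)C(C)(C)C)C[C@@H]1O | intermediate
12 | bromoacetyl bromide | BrCC(=O)Br | starting material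
13 | (2S,3S,5S)-5-(TBS-oxymethyl)-2-[2-(TBDPS-oxy)ethyl]oxolan-3-yl bromoacetate | CC(C)(C)[Si](c1ccccc1)(c1ccccc1)OCC[C@@H]1O[C@H](CO[Si](C)(C)C(C)(C)C)C[C@@H]1OC(=O)CBr | intermediate
14 | (2S,3S,5S)-2-[2-(TBDPS-oxy)ethyl]-5-(hydroxymethyl)oxolan-3-yl bromoacetate | CC(C)(C)[Si](c1ccccc1)(c1ccccc1)OCC[C@@H]1O[C@H](CO)C[C@@H]1OC(=O)CBr | intermediate
15 | (2S,3S,5S)-2-[2-(TBDPS-oxy)ethyl]-5-formyloxolan-3-yl bromoacetate | CC(C)(C)[Si](c1ccccc1)(c1ccccc1)OCC[C@@H]1O[C@H](C=O)C[C@@H]1OC(=O)CBr | intermediate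
16 | (1S,5R,6S,8S)-8-[2-(TBDPS-oxy)ethyl]-5-hydroxy-2,7-dioxabicyclo[4.2.1]nonan-3-one | CC(C)(C)[Si](c1ccccc1)(c1ccccc1)OCC[C@@H]1O[C@H]2C[C@@H]1OC(=O)C[C@H]2O | intermediate
17 | (1S,5R,6S,8S)-5-(TBS-oxy)-8-[2-(TBDPS-oxy)ethyl]-2,7-dioxabicyclo[4.2.1]nonan-3-one | CC(C)(C)[Si](c1ccccc1)(c1ccccc1)OCC[C@@H]1O[C@H]2C[C@@H]1OC(=O)C[C@H]2O[Si](C)(C)C(C)(C)C | intermediate
18 | 2-ethyl-1,3-dithiane | CCC1SCCCS1 | starting material
19 | 2-ethyl-2-lithio-1,3-dithiane | [Li]C1(CC)SCCCS1 | intermediate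
20 | (1S,5R,6S,8S)-5-(TBS-oxy)-8-[2-(TBDPS-oxy)ethyl]-3-(2-ethyl-1,3-dithian-2-yl)-2,7-dioxabicyclo[4.2.1]nonan-3-ol (C3 unassigned) | CC(C)(C)[Si](c1ccccc1)(c1ccccc1)OCC[C@@H]1O[C@H]2C[C@@H]1OC(O)(C3(CC)SCCCS3)C[C@H]2O[Si](C)(C)C(C)(C)C | intermediate
21 | (1S,3R,5R,6S,8S)-5-(TBS-oxy)-8-[2-(TBDPS-oxy)ethyl]-3-(2-ethyl-1,3-dithian-2-yl)-2,7-dioxabicyclo[4.2.1]nonane | CC(C)(C)[Si](c1ccccc1)(c1ccccc1)OCC[C@@H]1O[C@H]2C[C@@H]1O[C@@H](C3(CC)SCCCS3)C[C@H]2O[Si](C)(C)C(C)(C)C | intermediate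
22 | 1-[(1S,3R,5R,6S,8S)-5-(TBS-oxy)-8-[2-(TBDPS-oxy)ethyl]-2,7-dioxabicyclo[4.2.1]nonan-3-yl]propan-1-one | CC(C)(C)[Si](c1ccccc1)(c1ccccc1)OCC[C@@H]1O[C@H]2C[C@@H]1O[C@@H](C(=O)CC)C[C@H]2O[Si](C)(C)C(C)(C)C | intermediate
23 | (1R)-1-[(1S,3R,5R,6S,8S)-5-(TBS-oxy)-8-[2-(TBDPS-oxy)ethyl]-2,7-dioxabicyclo[4.2.1]nonan-3-yl]propan-1-ol | CC(C)(C)[Si](c1ccccc1)(c1ccccc1)OCC[C@@H]1O[C@H]2C[C@@H]1O[C@@H]([C@H](O)CC)C[C@H]2O[Si](C)(C)C(C)(C)C | intermediate
24 | (1S,3R,5R,6S,8S)-8-[2-(TBDPS-oxy)ethyl]-3-[(1R)-1-hydroxypropyl]-2,7-dioxabicyclo[4.2.1]nonan-5-ol | CC(C)(C)[Si](c1ccccc1)(c1ccccc1)OCC[C@@H]1O[C@H]2C[C@@H]1O[C@@H]([C@H](O)CC)C[C@H]2O | intermediate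
25 | (1S,3R,5S,6S,8S)-5-bromo-3-[(1S)-1-bromopropyl]-8-[2-(TBDPS-oxy)ethyl]-2,7-dioxabicyclo[4.2.1]nonane | CC(C)(C)[Si](c1ccccc1)(c1ccccc1)OCC[C@@H]1O[C@H]2C[C@@H]1O[C@@H]([C@@H](Br)CC)C[C@@H]2Br | intermediate
26 | 2-[(1S,3R,5S,6S,8S)-5-bromo-3-[(1S)-1-bromopropyl]-2,7-dioxabicyclo[4.2.1]nonan-8-yl]ethanol | OCC[C@@H]1O[C@H]2C[C@@H]1O[C@@H]([C@@H](Br)CC)C[C@@H]2Br | intermediate
27 | 2-[(1S,3R,5S,6S,8S)-5-bromo-3-[(1S)-1-bromopropyl]-2,7-dioxabicyclo[4.2.1]nonan-8-yl]acetaldehyde | O=CC[C@@H]1O[C@H]2C[C@@H]1O[C@@H]([C@@H](Br)CC)C[C@@H]2Br | intermediate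
28 | 1,3-bis(triisopropylsilyl)propyne | CC(C)[Si](C(C)C)(C(C)C)CC#C[Si](C(C)C)(C(C)C)C(C)C | starting material
29 | 3-lithio-1,3-bis(triisopropylsilyl)propyne | [Li]C(C#C[Si](C(C)C)(C(C)C)C(C)C)[Si](C(C)C)(C(C)C)C(C)C | intermediate
30 | (1S,3R,5S,6S,8S)-5-bromo-3-[(1S)-1-bromopropyl]-8-[(2Z)-5-(triisopropylsilyl)pent-2-en-4-yn-1-yl]-2,7-dioxabicyclo[4.2.1]nonane | CC(C)[Si](C(C)C)(C(C)C)C#C/C=C\C[C@@H]1O[C@H]2C[C@@H]1O[C@@H]([C@@H](Br)CC)C[C@@H]2Br | intermediate
31 | (1S,3R,5S,6S,8S)-5-bromo-3-[(1S)-1-bromopropyl]-8-[(2Z)-pent-2-en-4-yn-1-yl]-2,7-dioxabicyclo[4.2.1]nonane | C#C/C=C\C[C@@H]1O[C@H]2C[C@@H]1O[C@@H]([C@@H](Br)CC)C[C@@H]2Br | target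

**Step count.** Total: 21 steps. Longest linear sequence: 21 steps, from 1 to 31 (2, 12, 18 and 28 enter as purchased fragments).

**Steps most likely to fail**

Step 10. Intermolecular Reformatsky addition or plain reduction of the aldehyde may outrun the seven-membered closure, and reaction through the non-chelated aldehyde rotamer would erode the facial selectivity at C10. The fallback sets out from 11 and comes back at 17; it forms the C10–C11 bond intermolecularly and closes the ring at the acyl–oxygen bond instead. Acetylation of 11 (Ac2O, pyridine, DMAP) gives the C7 acetate F1. CSA in MeOH removes the primary TBS ether to give the hydroxymethyl acetate F2, and Dess–Martin oxidation gives the formyl acetate F3. A Mukaiyama aldol addition of the TBS ketene acetal of methyl acetate (BF3·OEt2, CH2Cl2, −78 °C) follows; with a non-chelating Lewis acid, Felkin–Anh addition should give the 10R β-hydroxy methyl ester F4. TBSOTf and 2,6-lutidine give the C10 silyl ether F5, and LiOH in aqueous THF cleaves both the methyl ester and the acetate to the seco acid F6. Yamaguchi lactonisation (2,4,6-trichlorobenzoyl chloride, Et3N, THF; then DMAP, toluene, high dilution) closes the lactone and rejoins the route at 17.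

Step 13. The oxocarbenium ion next to the fully substituted dithiane carbon may be diverted by sulfur participation (1,2-sulfur shift, ring expansion) or lose a proton to an enol ether instead of taking up hydride, and the hindered open hydroxy ketone may fail to close. The fallback sets out from 17 and comes back at 22; it sets C12 by hydroboration instead of ionic reduction. Methylenation of 17 with Cp2TiMe2 (toluene, 70 °C) gives the exocyclic enol ether F7. Hydroboration–oxidation (BH3·THF, 0 °C; then NaOH, H2O2), with boron on the exocyclic carbon and hydrogen delivered to C12 from the face turned to the C8 bridge, gives the hydroxymethyl ether F8. Dess–Martin oxidation gives the aldehyde F9, EtMgBr (THF, −78 °C) gives the C13 carbinol epimer mixture F10, and Dess–Martin oxidation of that mixture gives ketone 22.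

Step 17. With two hydroxyls activated in one pot, one alkoxyphosphonium centre may be captured by the other hydroxyl (ether formation across C10/C13) or by a neighbouring ring oxygen, giving retention or rearrangement; elimination may also compete at the hindered ring position. The fallback sets out from 24 and comes back at 25; both hydroxyls are first turned into sulfonates, so that no free hydroxyl remains, and bromide is then brought in as an external nucleophile. ClCH2SO2Cl and pyridine (CH2Cl2, 0 °C) give the bis(chloromethanesulfonate) F11. Displacement with Bu4NBr (toluene, 60 °C) proceeds with SN2 inversion at C10 and C13 and gives 25.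

**Further compounds**

F1 | step 10 | (2S,3S,5S)-5-(TBS-oxymethyl)-2-[2-(TBDPS-oxy)ethyl]oxolan-3-yl acetate | CC(C)(C)[Si](c1ccccc1)(c1ccccc1)OCC[C@@H]1O[C@H](CO[Si](C)(C)C(C)(C)C)C[C@@H]1OC(C)=O
F2 | step 10 | (2S,3S,5S)-2-[2-(TBDPS-oxy)ethyl]-5-(hydroxymethyl)oxolan-3-yl acetate | CC(C)(C)[Si](c1ccccc1)(c1ccccc1)OCC[C@@H]1O[C@H](CO)C[C@@H]1OC(C)=O
F3 | step 10 | (2S,3S,5S)-2-[2-(TBDPS-oxy)ethyl]-5-formyloxolan-3-yl acetate | CC(C)(C)[Si](c1ccccc1)(c1ccccc1)OCC[C@@H]1O[C@H](C=O)C[C@@H]1OC(C)=O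
F4 | step 10 | methyl (3R)-3-[(2S,4S,5S)-4-acetoxy-5-[2-(TBDPS-oxy)ethyl]oxolan-2-yl]-3-hydroxypropanoate | CC(C)(C)[Si](c1ccccc1)(c1ccccc1)OCC[C@@H]1O[C@H]([C@H](O)CC(=O)OC)C[C@@H]1OC(C)=O
F5 | step 10 | methyl (3R)-3-[(2S,4S,5S)-4-acetoxy-5-[2-(TBDPS-oxy)ethyl]oxolan-2-yl]-3-(TBS-oxy)propanoate | CC(C)(C)[Si](c1ccccc1)(c1ccccc1)OCC[C@@H]1O[C@H]([C@H](O[Si](C)(C)C(C)(C)C)CC(=O)OC)C[C@@H]1OC(C)=O
F6 | step 10 | (3R)-3-(TBS-oxy)-3-[(2S,4S,5S)-5-[2-(TBDPS-oxy)ethyl]-4-hydroxyoxolan-2-yl]propanoic acid | CC(C)(C)[Si](c1ccccc1)(c1ccccc1)OCC[C@@H]1O[C@H]([C@H](O[Si](C)(C)C(C)(C)C)CC(=O)O)C[C@@H]1O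
F7 | step 13 | (1S,5R,6S,8S)-5-(TBS-oxy)-8-[2-(TBDPS-oxy)ethyl]-3-methylidene-2,7-dioxabicyclo[4.2.1]nonane | CC(C)(C)[Si](c1ccccc1)(c1ccccc1)OCC[C@@H]1O[C@H]2C[C@@H]1OC(=C)C[C@H]2O[Si](C)(C)C(C)(C)C
F8 | step 13 | [(1S,3R,5R,6S,8S)-5-(TBS-oxy)-8-[2-(TBDPS-oxy)ethyl]-2,7-dioxabicyclo[4.2.1]nonan-3-yl]methanol | CC(C)(C)[Si](c1ccccc1)(c1ccccc1)OCC[C@@H]1O[C@H]2C[C@@H]1O[C@@H](CO)C[C@H]2O[Si](C)(C)C(C)(C)C
F9 | step 13 | (1S,3R,5R,6S,8S)-5-(TBS-oxy)-8-[2-(TBDPS-oxy)ethyl]-2,7-dioxabicyclo[4.2.1]nonane-3-carbaldehyde | CC(C)(C)[Si](c1ccccc1)(c1ccccc1)OCC[C@@H]1O[C@H]2C[C@@H]1O[C@@H](C=O)C[C@H]2O[Si](C)(C)C(C)(C)C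
F10 | step 13 | 1-[(1S,3R,5R,6S,8S)-5-(TBS-oxy)-8-[2-(TBDPS-oxy)ethyl]-2,7-dioxabicyclo[4.2.1]nonan-3-yl]propan-1-ol (both carbinol epimers) | CC(C)(C)[Si](c1ccccc1)(c1ccccc1)OCC[C@@H]1O[C@H]2C[C@@H]1O[C@@H](C(O)CC)C[C@H]2O[Si](C)(C)C(C)(C)C
F11 | step 17 | bis(chloromethanesulfonate) of 24 | CC(C)(C)[Si](c1ccccc1)(c1ccccc1)OCC[C@@H]1O[C@H]2C[C@@H]1O[C@@H]([C@H](OS(=O)(=O)CCl)CC)C[C@H]2OS(=O)(=O)CCl
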